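The pitfall in the south run is to take its even decay for a constant of the starting material, when every turnover passes through the catalyst, and the east run charges 1.50 mM of catalyst where the south run has 0.600 mM.

| flask | starting material | partner | catalyst | target | time |
|---|---|---|---|---|---|
| south | 120 mM | 240 mM | 0.600 mM |  |  |
| west | 60.0 mM | 180 mM | 0.600 mM |  |  |
| north-west | 120 mM | 240 mM | 0.600 mM | 60.0 mM |  |
| north-east | 240 mM | 240 mM | 0.600 mM |  |  |
| east | 120 mM | 240 mM | 1.50 mM |  | 45 min |

| run | time / min | [starting material] / mM |
|---|---|---|
| south run | 6.4 | 108.2 |
| south run | 13 | 97.2 |
| south run | 19 | 87.5 |
| south run | 26 | 77.5 |
| south run | 32 | 70.7 |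
| south run | 39 | 62.4 |
| south run | 45 | 56.5 |
| west run | 6.4 | 53.2 |
| west run | 13 | 47.9 |
| west run | 19 | 42.9 |
| west run | 26 | 38.4 |
| west run | 32 | 35.7 |
| west run | 39 | 31.5 |
| west run | 45 | 27.5 |
| north-west run | 6.4 | 108.8 |
| north-west run | 13 | 98.1 |
| north-west run | 19 | 87.5 |
| north-west run | 26 | 78.0 |
| north-west run | 32 | 70.9 |
| north-west run | 39 | 62.5 |
| north-west run | 45 | 57.2 |
| north-east run | 6.4 | 218.1 |
| north-east run | 13 | 197.5 |
| north-east run | 19 | 179.5 |
| north-east run | 26 | 162.6 |
| north-east run | 32 | 147.6 |
| north-east run | 39 | 134.2 |
| north-east run | 45 | 123.7 |

(scatter of a reading: 0.6 mM)

- reaction order in [partner] at the outset, round the charge of the south run, defined at two percent of the starting material turned into target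
- reaction order in [starting material] at the outset, round the charge of the south run, defined at two percent of the starting material turned into target (one fixed amount of target, the same in the runs compared)
- the west run starts with 60.0 mM less of starting material and of partner than the south run, and with no target. Compared where both hold the same amount of starting material, once fifteen percent of what the west run was charged with has turned into target, is the west run faster, slower or alike (within a tenth)?
- starting material in the east run at 45 min, as a share of the starting material charged
- which of these the readings show (the product ties up the catalyst / the product kills the catalyst / the substrate ties up the catalyst)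

- Overall: starting material + partner -> target, with catalyst as catalyst.
- Constant volume, constant temperature.
- Bound and free are read together.
- "The second partner" is partner.
- An order is taken over about fifteen percent of the charge, up and down.

In the south run c(starting material) falls from 120 mM to 56.5 mM in 45 min, which gives 41.4 min: the half-life of the starting material at a stated catalyst charge, a reading with the scatter of its points. Starting material is the limiting reagent of the south run, with 120 mM against 240 mM of partner.

Slowly, then. In the first instants of the south run c(starting material) drops to 108.2 mM by 6.4 min, and the stretch up to 19 min gives a half-life of 41.7 min, so the decay is close to pseudo-first-order. Near the middle, the south run holds about 60.0 mM of starting material, 180 mM of partner and 60.0 mM of target. The west run is charged with those amounts of starting material and partner but no target, and it crosses 30.0 mM a little after 39 min, where it reads 31.5 mM, and before 45 min, where it reads 27.5 mM; the half-life of 41.4 min falls in that gap. The north-west run, with 60.0 mM of target added, reads 57.2 mM at 45 min against 56.5 mM in the south run, a gap of 0.700 mM beside a scatter of 0.6 mM. At that end point the south run has about 176 mM of partner left. The north-east run, charged with 240 mM of starting material and 240 mM of partner, reads as a half-life of 47.1 min, longer than in the south run.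

The south, west, north-west and north-east runs each hold 0.600 mM of catalyst, so for the east run it is an assumption that the half-life shrinks in step with the catalyst charge. That gives 16.6 min, so 45 min counts 2.72 half-lives and leaves 15.2 % of the charge. The forecast expects a little more, 15.5 %. It puts the orders at 0.25 in partner and 0.87 in starting material, calls the west run alike, and concludes that the substrate ties up the catalyst: “This is mild saturation: the substrate ties up some catalyst.”

The steps behind the readings are these.

    catalyst + partner ⇌ catalyst-reagent complex, settled at all times (43.00 M⁻¹)
    catalyst-reagent complex + starting material → target + catalyst (33.12 M⁻¹ min⁻¹)
    catalyst + starting material ⇌ idle catalyst-substrate complex, settled at all times (8.360 M⁻¹)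

The east run holds 15.5 % of its charge at 45 min. The orders come out at 0.17 in partner, lower than the forecast's figure, and 0.94 in starting material; the west run is alike, with a rate ratio of 1.0 to the south run, and the substrate ties up the catalyst. That share of 15.5 % amounts to 2.69 half-lives in the east run, beside the 2.72 counted. Carried to the west run, at the same 0.600 mM of catalyst, the half-life of 41.4 min stands beside the 41.7 min in which target there reaches half of the starting material charged.

All runs stem from a simulated flask for substances that don't exist; noise was put on by code.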